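## Structural features

The target is an achiral 18-membered macrocycle built from four benzene rings. Ring A is 1,2,4-trisubstituted (OH at C1, ethylene bridge at C3, ether oxygen at C4), ring B is a para-phenylene, ring C is 1,2,4-trisubstituted (OH, an ether oxygen ortho to it, a bridge para to the OH), and ring D is a meta-phenylene. The rings are joined in the order ring A–CH2CH2–ring B–O–ring C–CH2CH2–ring D–O–ring A, giving two bibenzyl units and two diaryl ethers. There is no stereocentre, so no stereocentres stand next to each other; the only stereogenic carbon in the route is transient and racemic. The fragile groups are the two electron-rich phenols: ring A is a hydroquinone mono-aryl ether and ring C a catechol mono-aryl ether, both prone to oxidation, so they are unveiled late. The real difficulty lies in closing a ring made of four rigid arenes and in forming the ring A–O–ring D ether next to the ortho bridge. The key step exploits the adjacency on ring A of the oxygen-bearing C4 and the bridge-bearing C3, with the hydroxyl at C1 para to the ether oxygen. The unit O–C4–C3–CH2CH2 is the aromatised form of the O–CH2–C(=O)–CH2CH2 unit of a flexible aryloxymethyl ketone. C1, C2, C5 and C6 with the phenol oxygen are the four carbons and the carbonyl oxygen of a vinyl ketone.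

## Logic of the disconnections

**21 to 20.** The O–CH3 bond on ring C is restored. The ring C oxygen must stay masked throughout, because a free hydroxyl ortho to the diaryl ether would compete in both ether formations and in the enolate chemistry. A methyl ether survives hydrogenation, lithium amide, carbonate base and selenium chemistry. The forward step must cleave one aryl methyl ether while sparing two diaryl ethers and a free phenol.

**20 to 16.** The ring A phenol is read as the tautomer of a cyclohexa-2,5-dienone, and the C5=C6 unsaturation is removed. Ring A thereby becomes a cyclohexenone and the macrocycle gains sp3 carbons and flexibility. The forward dehydrogenation must occur on the α′ side of the carbonyl and must avoid acid, so that the aryloxy group at C4 is not lost.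

**16 to 12 and 13.** The C2=C3 double bond and the C4–C5 single bond of the cyclohexenone are cut. This removes ring A entirely and leaves a macrocycle with only three arenes, in which the future C4 and C3 are an O–CH2–C(=O) unit. The forward annulation must alkylate the aryloxy-bearing α-carbon rather than the bridge-side methylene, must close the ring from the methyl carbon of the new side chain onto the macrocyclic carbonyl, and must not expel the aryloxy group.

**12 to 11.** The ring D O–CH2 bond is cut. This is the most flexible position of the macrocycle, and an SN2 reaction at a halomethyl ketone is among the fastest ether formations, so no arene has to bend during closure. The forward step needs high dilution, a single free phenol (ring D) and a masked ring C oxygen.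

**11 to 8.** The C–Br bond is removed, leaving a methyl ketone. The forward halogenation must be confined to the methyl carbon, which calls for kinetic enolisation and for temporary silylation of the ring D phenol.

**8 to 7.** The bridge C=C and the benzyl group on the ring D oxygen are put back. A single hydrogenation then does two jobs in the forward direction, provided the dialkyl ketone and the diaryl ether stay untouched.

**7 to 5 and 6.** The ring C carbon–oxygen bond of the ring B–O–ring C ether is cut. This is the convergent cut: 6 brings ring B, the bridge, the future C3 and the future C4 in one piece. The forward copper coupling must work on an electron-rich bromide flanked by a methoxy group in the presence of an enolisable methyl ketone. No aldehyde may be present at this stage, which is why the olefination comes first, and 6 must be the only phenol, which is why ring D is benzylated.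

**5 to 3 and 4.** The C=C of the ring C–ring D bridge is cut (Wittig). The alkene geometry is irrelevant, and no metal is used, so the aryl bromide is preserved for the coupling.

**3 to 1 and 2.** The C–P bond is cut; the forward step is a simple quaternisation.

## Other disconnections considered

**Alternative 1:** The cut is the ring B–O–ring C ether, between the ring B oxygen and the ring C carbon ortho to the ring C hydroxyl. In the forward direction the open-chain bisphenol A1 carries ring C as a 2,6-dibromophenol, ring B as a 2,6-dichlorophenol and ring A as its methyl ether. It would be electrolysed at constant current in methanol with LiClO4. The more easily oxidised dibromophenol should become a phenoxonium-type species, which the ring B oxygen attacks at a bromine-bearing ortho carbon. Zinc in acetic acid would then reduce the bromodienone to the halogenated macrocycle A2.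

- In its favour: the ring C hydroxyl emerges free, an ether ortho to a hydroxyl is formed without a metal catalyst, and ring closure coincides with the last ether bond between two bibenzyl halves.
- Against it here: three halogens remain in A2 and must be removed. The hindered ring A–O–ring D ether still has to be made by copper coupling on the way to A1. Site selectivity rests on modest differences in oxidation potential among three electron-rich rings. Closure happens at sp2 centres with all four arenes already rigid, at a dilution where intermolecular coupling competes.
- Comparison on structure: the chosen plan closes the macrocycle on an sp3 chain before ring A exists and introduces the strain only at aromatisation, whereas A2 must bear it in the cyclisation transition state.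
- Comparison on mechanism: a polar two-electron SN2 closure is easier to predict than an anodic oxidation.
- Comparison on step economy: halogenation, dehalogenation and demethylation make it unlikely to be shorter.
- Alternative 1 is the better plan in that all four arenes are bought rather than built and ring C needs no protecting group. The two plans are equal in ending with the cleavage of one methyl ether.

**Alternative 2:** The cut removes two C–C bonds of ring B. Ring B then arises from a 2-aryloxybutadiene on the ring C oxygen and an ethynyl ketone linked through a CH2 group to ring A, both contained in A3. In the forward direction A3 would be heated in dilute toluene with a mild Lewis acid, and a [4+2] cycloaddition would give the macrocyclic 1-acyl-4-aryloxycyclohexa-1,4-diene A4.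

- In its favour: the regiochemistry is inherently right, since a 2-donor diene and an acceptor alkyne give the 1,4 pattern of ring B. Two C–C bonds and the macrocycle form together, and the ring B–O–ring C linkage needs no aryl coupling.
- Against it here: a cycloaddition that has to close an 18-membered ring gains little effective molarity, so at high dilution it must compete with dimerisation and polymerisation of the diene. The aryloxydiene is an enol ether, labile to the Lewis acid and to traces of water. The ynone carries an acidic benzylic CH2 and can isomerise. After the key step the tether carbonyl must be deoxygenated, in addition to aromatisation and two demethylations. A3 still contains the hindered ring A–O–ring D ether.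
- Comparison on structure: both plans build one arene de novo and aromatise it afterwards. The chosen plan separates ring closure (SN2) from ring construction (annulation); Alternative 2 merges them into one demanding event.
- Comparison on step economy: the deoxygenation and the preparation of diene and ynone should make it longer.
- Alternative 2 is the better plan in regiochemical certainty, because no competition between enolisable sites arises, and in the ease of aromatising a 1,4-diene compared with dehydrogenating an enone.

**Alternative 3:** The cut is the ring A–O–ring D ether at the ring D carbon, with ring D disguised as a 3-chlorocyclohex-2-enone in the phenol A5. In the forward direction Cs2CO3 in dilute DMF would make the ring A phenoxide add to the chlorine-bearing carbon and expel chloride, closing the ring to the racemic macrocyclic vinylogous aryl ester A6.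

- In its favour: the ether next to the ortho bridge, the hardest C–O bond of the target for copper chemistry, is made by a facile addition–elimination on an unhindered sp2 carbon. The ring closes on a partly saturated, flexible ring D surrogate. No metal is needed and there is no question of site selectivity.
- Against it here: the carbonyl of A6 sits on a ring D carbon that is C–H in the target. A plain dehydrogenation would leave a surplus hydroxyl, so a deoxygenative aromatisation of several steps is required. These steps pass through vinylogous ester or enol ether stages that can hydrolyse with loss of the ether just formed. The chloroenone side chain of A5 adds preparative steps, and two methyl ethers must be removed.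
- Comparison on structure: both plans hide one arene as a cyclohexenone and cyclise on a flexible framework. In the chosen plan every atom of the annulation partner stays in the target and the carbonyl oxygen becomes the ring A phenol, whereas Alternative 3 must discard an oxygen.
- Alternative 3 is the better plan in the simplicity of its key step: one bond, no site selectivity, and the macrocycle and the hindered ether closed at once. The two plans are equal in creating a transient racemic centre of no consequence and in needing a final dehydrogenation.

Key step: step 7

Assumption: 3-(benzyloxy)benzyl bromide (1) is taken as a purchasable source of ring D, so that one hydrogenation can saturate the bridge and free the ring D phenol.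

Remark on the structures: an atom-by-atom mapping of 12 and 16 onto the target confirms an 18-membered ring, a meta-linked ring D and the ring C methoxy para to its bridge, so no structural correction is needed. 16 contains one stereogenic carbon and is expected as a racemate.

## Steps

Step 1
Reactants: 1 3-(benzyloxy)benzyl bromide; 2 triphenylphosphine
Product: 3 [3-(benzyloxy)benzyl]triphenylphosphonium bromide
Conditions: toluene, reflux
Reagents that add atoms: none
Why: SN2 quaternisation of the phosphine by a benzylic bromide; the salt should crystallise from the hot solvent.

Step 2
Reactants: 3 [3-(benzyloxy)benzyl]triphenylphosphonium bromide; 4 3-bromo-4-methoxybenzaldehyde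
Product: 5 4-{2-[3-(benzyloxy)phenyl]ethenyl}-2-bromo-1-methoxybenzene (E/Z mixture)
Conditions: KOtBu, THF, 0 °C → rt
Reagents that add atoms: none
Why: Wittig olefination of a semi-stabilised benzylic ylide with an aromatic aldehyde; an E/Z mixture is acceptable because the double bond is hydrogenated in step 4. Placing the olefination before the ether coupling means that aldehyde and methyl ketone never meet under base.

Step 3
Reactants: 5 4-{2-[3-(benzyloxy)phenyl]ethenyl}-2-bromo-1-methoxybenzene; 6 4-(4-hydroxyphenyl)butan-2-one (raspberry ketone)
Product: 7 4-[4-(5-{2-[3-(benzyloxy)phenyl]ethenyl}-2-methoxyphenoxy)phenyl]butan-2-one (E/Z mixture)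
Conditions: CuI (10 mol%), N,N-dimethylglycine·HCl (30 mol%), Cs2CO3, 1,4-dioxane, 100 °C
Reagents that add atoms: none
Why: Ullmann-type C–O coupling catalysed by monovalent copper with an amino acid ligand; 6 is the only phenol present because ring D is benzylated. The heterogeneous carbonate base should leave the methyl ketone, the stilbene and the benzyl ether untouched.

Step 4
Reactants: 7 4-[4-(5-{2-[3-(benzyloxy)phenyl]ethenyl}-2-methoxyphenoxy)phenyl]butan-2-one
Product: 8 4-(4-{5-[2-(3-hydroxyphenyl)ethyl]-2-methoxyphenoxy}phenyl)butan-2-one
Conditions: H2 (1 atm), Pd/C, EtOAc–EtOH, rt
Reagents that add atoms: none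
Why: Catalytic hydrogenation saturates the stilbene double bond and hydrogenolyses the benzyl ether in one operation; the non-benzylic dialkyl ketone, the aryl methyl ether and the diaryl ether are inert under these conditions.

Step 5
Reactants: 8 4-(4-{5-[2-(3-hydroxyphenyl)ethyl]-2-methoxyphenoxy}phenyl)butan-2-one
Product: 11 1-bromo-4-(4-{5-[2-(3-hydroxyphenyl)ethyl]-2-methoxyphenoxy}phenyl)butan-2-one, via bis-silyl enol ether 9 (not isolated), via silyl-protected bromoketone 10 (not isolated)
Conditions: LiN(iPr)2 (2.2 equiv), THF, −78 °C; Me3SiCl; then NBS, NaHCO3, THF, −78 → 0 °C; 1 M HCl work-up
Reagents that add atoms: N-bromosuccinimide, BrN1C(=O)CCC1=O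
Why: Kinetic deprotonation of a methyl ketone by a hindered lithium amide takes place at the methyl group, and silylation traps the terminal enol ether while masking the ring D phenol. N-Bromosuccinimide should brominate the silyl enol ether much faster than any arene (silyl enol ether bromination), and the acidic work-up returns the phenol.

Step 6
Reactants: 11 1-bromo-4-(4-{5-[2-(3-hydroxyphenyl)ethyl]-2-methoxyphenoxy}phenyl)butan-2-one
Product: 12 18-membered macrocyclic aryloxymethyl ketone (ring D–O–CH2–C(=O)–CH2CH2–ring B; ring C methyl ether)
Conditions: Cs2CO3, MeCN, 60 °C, slow addition (final ca. 2 mM)
Reagents that add atoms: none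
Why: Intramolecular Williamson ether synthesis; SN2 displacement at a halomethyl ketone by a caesium phenoxide is very fast, which with slow addition should favour ring closure over oligomer formation. The closing chain is flexible, so no arene has to bend in the transition state.

Step 7
Reactants: 12 18-membered macrocyclic aryloxymethyl ketone; 13 methyl vinyl ketone
Product: 16 macrocyclic 4-aryloxy-3-alkylcyclohex-2-enone (racemic), via Michael adduct 14 (not isolated), via ketol 15 (not isolated)
Conditions: KOtBu (0.15 equiv), THF–tBuOH, 0 °C, 13 (1.2 equiv) added slowly; then AcOH, pyrrolidine (1 equiv), 45 °C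
Reagents that add atoms: none
Why: Catalytic alkoxide forms the enolate on the aryloxy-bearing α-carbon of 12, which adds to 13 (Michael addition) to give 14; after neutralisation, pyrrolidinium acetate converts the new methyl ketone into its enamine, whose terminal carbon adds to the macrocyclic carbonyl to give 15, and loss of water gives 16. The closest known reaction type is the Robinson annulation of α-oxygenated ketones with 13, combined with the amine-mediated aldol condensation of 1,5-diketones. The six-membered carbocycle closes by a 6-(enolexo)-exo-trig aldol addition followed by dehydration, and the 18-membered ring is not opened. The aryloxy-bearing carbon becomes stereogenic with no controlling element, so 16 is racemic; this centre and those of 15 disappear on dehydration and later aromatisation. The first selectivity needed is the site of conjugate addition: the O–CH2 protons are the most acidic in 12 because of the inductive effect of the aryloxy group, so under equilibrating catalytic base that enolate should dominate, and slow addition of a small excess of 13 limits a second alkylation. The second is the direction of the aldol closure: the unhindered methyl ketone is the one expected to form the enamine, and the aryloxy-substituted carbonyl is the more electrophilic, which should disfavour attack of the bridge-side methylene on the methyl ketone. The aryloxy group sits α to the ketone in 14 and γ to the carbonyl in 16, positions from which no E1cB loss is possible, and strong acid is avoided so that 16 neither isomerises to an enol ether nor ionises at the allylic carbon.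

Step 8
Reactants: 16 macrocyclic 4-aryloxy-3-alkylcyclohex-2-enone
Product: 20 ring C O-methyl ether of the target (ring A phenol), via selenide 17 (not isolated), via selenoxide 18 (not isolated), via cyclohexadienone 19 (not isolated)
Conditions: LiN(iPr)2, THF, −78 °C; PhSeCl; then mCPBA (1.0 equiv), CH2Cl2, −78 °C; iPr2NH, → rt
Reagents that add atoms: none
Why: Kinetic α′-deprotonation and selenenylation at C6, oxidation to the selenoxide and syn-elimination towards C5 give the cross-conjugated dienone, whose C4–H tautomerises at once to the ring A phenol (selenoxide elimination, then dienone–phenol tautomerisation). One equivalent of peracid at low temperature with an amine scavenger should protect the new electron-rich phenol, and the absence of acid keeps the aryloxy group in place.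

Step 9
Reactants: 20 ring C O-methyl ether of the target
Product: 21 target macrocyclic bis(bibenzyl) diphenol
Conditions: BBr3, CH2Cl2, −78 → 0 °C; then H2O
Reagents that add atoms: none
Why: Lewis acid cleavage of the aryl methyl ether by BBr3, with bromide attacking the methyl group of the boron-complexed ether. The diaryl ethers offer no sp3 carbon for this attack and should survive, and the ring A phenol is only borylated and released on hydrolysis.

## Compound list

1 | 3-(benzyloxy)benzyl bromide [1-(benzyloxy)-3-(bromomethyl)benzene] | BrCc1cccc(OCc2ccccc2)c1 | starting material
2 | triphenylphosphine | c1ccc(cc1)P(c1ccccc1)c1ccccc1 | starting material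
3 | [3-(benzyloxy)benzyl]triphenylphosphonium bromide | [Br-].C(c1cccc(OCc2ccccc2)c1)[P+](c1ccccc1)(c1ccccc1)c1ccccc1 | intermediate
4 | 3-bromo-4-methoxybenzaldehyde | COc1ccc(C=O)cc1Br | starting material
5 | 4-{2-[3-(benzyloxy)phenyl]ethenyl}-2-bromo-1-methoxybenzene (E/Z mixture) | COc1ccc(C=Cc2cccc(OCc3ccccc3)c2)cc1Br | intermediate
6 | 4-(4-hydroxyphenyl)butan-2-one (raspberry ketone) | CC(=O)CCc1ccc(O)cc1 | starting material
7 | 4-[4-(5-{2-[3-(benzyloxy)phenyl]ethenyl}-2-methoxyphenoxy)phenyl]butan-2-one (E/Z mixture) | CC(=O)CCc1ccc(cc1)Oc1cc(C=Cc2cccc(OCc3ccccc3)c2)ccc1OC | intermediate
8 | 4-(4-{5-[2-(3-hydroxyphenyl)ethyl]-2-methoxyphenoxy}phenyl)butan-2-one | CC(=O)CCc1ccc(cc1)Oc1cc(CCc2cccc(O)c2)ccc1OC | intermediate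
9 | bis(trimethylsilyl) derivative of 8: terminal trimethylsilyl enol ether with ring D O–SiMe3 | C=C(O[Si](C)(C)C)CCc1ccc(cc1)Oc1cc(CCc2cccc(O[Si](C)(C)C)c2)ccc1OC | intermediate (not isolated)
10 | 1-bromo-4-[4-(2-methoxy-5-{2-[3-(trimethylsilyloxy)phenyl]ethyl}phenoxy)phenyl]butan-2-one | BrCC(=O)CCc1ccc(cc1)Oc1cc(CCc2cccc(O[Si](C)(C)C)c2)ccc1OC | intermediate (not isolated)
11 | 1-bromo-4-(4-{5-[2-(3-hydroxyphenyl)ethyl]-2-methoxyphenoxy}phenyl)butan-2-one | BrCC(=O)CCc1ccc(cc1)Oc1cc(CCc2cccc(O)c2)ccc1OC | intermediate
12 | 18-membered macrocyclic aryloxymethyl ketone (ring D–O–CH2–C(=O)–CH2CH2–ring B, ring C methyl ether) | O=C1COc2cccc(c2)CCc2ccc(OC)c(c2)Oc2ccc(cc2)CC1 | intermediate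
13 | methyl vinyl ketone (but-3-en-2-one) | CC(=O)C=C | starting material
14 | Michael adduct: 12 with a 3-oxobutyl group on the aryloxy-bearing α-carbon (racemic) | CC(=O)CCC1Oc2cccc(c2)CCc2ccc(OC)c(c2)Oc2ccc(cc2)CCC1=O | intermediate (not isolated)
15 | ketol: 4-aryloxy-3-hydroxy-3-alkylcyclohexanone fused to the macrocycle (racemic, mixture of diastereomers) | O=C1CCC2Oc3cccc(c3)CCc3ccc(OC)c(c3)Oc3ccc(cc3)CCC2(O)C1 | intermediate (not isolated)
16 | macrocyclic 4-aryloxy-3-alkylcyclohex-2-enone (racemic) | O=C1C=C2C(CC1)Oc1cccc(c1)CCc1ccc(OC)c(c1)Oc1ccc(cc1)CC2 | intermediate
17 | 6-(phenylselanyl) derivative of 16 (racemic, mixture of diastereomers) | O=C1C=C2C(CC1[Se]c1ccccc1)Oc1cccc(c1)CCc1ccc(OC)c(c1)Oc1ccc(cc1)CC2 | intermediate (not isolated)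
18 | selenoxide of 17 (mixture of diastereomers) | O=C1C=C2C(CC1[Se](=O)c1ccccc1)Oc1cccc(c1)CCc1ccc(OC)c(c1)Oc1ccc(cc1)CC2 | intermediate (not isolated)
19 | macrocyclic 4-aryloxy-3-alkylcyclohexa-2,5-dienone (racemic) | O=C1C=C2C(C=C1)Oc1cccc(c1)CCc1ccc(OC)c(c1)Oc1ccc(cc1)CC2 | intermediate (not isolated)
20 | ring C O-methyl ether of the target (ring A phenol free) | Oc1ccc2c(c1)CCc1ccc(cc1)Oc1cc(ccc1OC)CCc1cccc(c1)O2 | intermediate
21 | target macrocyclic bis(bibenzyl) diphenol (achiral) | Oc1ccc2c(c1)CCc1ccc(cc1)Oc1cc(ccc1O)CCc1cccc(c1)O2 | target

## Step count and least certain steps

Total step count: 9. Longest linear sequence: 9 steps (1 to 21 through 3, 5, 7, 8, 11, 12, 16 and 20).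

**Step 7 (key step).** The most likely failures are loss of site control in the conjugate addition (addition through the bridge-side enolate, or a second addition at the aryloxy carbon), base-induced polymerisation of 13, and ring closure in the other aldol direction, in which the bridge-side methylene attacks the methyl ketone. All of these arise because 12 and 14 each offer more than one enolisable position of similar reactivity. The fallback sets out from 12. The aryloxy-side enol is fixed beforehand as the trimethylsilyl enol ether F1 by soft enolisation at the more acidic O–CH2 position (Me3SiOTf, Et3N, CH2Cl2, 0 °C). F1 is then added to 13 in a Mukaiyama–Michael reaction (TiCl4, CH2Cl2, −78 °C) to give 14, which is now isolated and purified. The ring is closed separately with pyrrolidinium acetate, and the fallback comes back to the route at 16.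

**Step 3.** The coupling may be sluggish because the bromide is electron-rich and flanked by a methoxy group, and during long heating the methyl ketone may self-condense under base. The fallback replaces copper coupling by nucleophilic aromatic substitution on an activated ring B and sets out from 3.
- Wittig reaction of 3 with isovanillin (3-hydroxy-4-methoxybenzaldehyde, two equivalents of KOtBu) gives the hydroxystilbene F2.
- Substitution of 4-fluorobenzaldehyde by F2 (K2CO3, DMF, 120 °C) gives the aryloxybenzaldehyde F3.
- Claisen–Schmidt condensation of F3 with acetone (aqueous NaOH) gives the enone F4.
- Hydrogenation of F4 (H2, Pd/C) saturates both double bonds and removes the benzyl group, and the fallback comes back to the route at 8.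

**Step 5.** Regiocontrol may erode if the kinetic enolate equilibrates to the internal position before silylation, and an electron-rich ring may be brominated. The fallback delivers the halomethyl carbon as a nucleophile to an ester instead of halogenating an enol derivative, and sets out from 5.
- Copper coupling of 5 with methyl 3-(4-hydroxyphenyl)propanoate under the conditions of step 3 gives the ester F5.
- Hydrogenation (H2, Pd/C) gives the phenol ester F6.
- Chloromethyllithium generated in the flask (ICH2Cl, MeLi·LiBr, THF, −78 °C, one extra equivalent of MeLi for the phenol) converts F6 into the chloromethyl ketone F7.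
- F7 is cyclised under the conditions of step 6 with added NaI, and the fallback comes back to the route at 12.

**Step 6.** Intermolecular alkylation may outrun ring closure and give oligomers, and the halomethyl ketone may degrade under base (Favorskii-type or aldol pathways). The fallback closes the same bond under neutral conditions and sets out from 8. The bis-silyl compound 9 is made as in step 5 and subjected to Rubottom oxidation (mCPBA, then dilute acid) to give the hydroxymethyl ketone F8. F8 is cyclised by a Mitsunobu etherification (PPh3, DIAD, toluene, high dilution, slow addition), and the fallback comes back to the route at 12.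

**Step 8.** Competing deprotonation at the aryloxy-bearing γ-carbon, or over-oxidation of the newly formed electron-rich phenol by selenium-derived oxidants, may lower the efficiency. The fallback sets out from 16. The kinetic enolate is trapped as the trimethylsilyl dienol ether F9 (LiN(iPr)2, Me3SiCl, THF, −78 °C). F9 is dehydrogenated by a Saegusa–Ito oxidation with divalent palladium (Pd(OAc)2, MeCN, rt) to 19, which tautomerises, and the fallback comes back to the route at 20.

## Further compounds

F1 | step 7 | trimethylsilyl enol ether of 12 on the aryloxy side (geometry not defined) | C[Si](C)(C)OC1=COc2cccc(c2)CCc2ccc(OC)c(c2)Oc2ccc(cc2)CC1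
F2 | step 3 | 5-{2-[3-(benzyloxy)phenyl]ethenyl}-2-methoxyphenol (E/Z mixture) | COc1ccc(C=Cc2cccc(OCc3ccccc3)c2)cc1O
F3 | step 3 | 4-(5-{2-[3-(benzyloxy)phenyl]ethenyl}-2-methoxyphenoxy)benzaldehyde (E/Z mixture) | O=Cc1ccc(cc1)Oc1cc(C=Cc2cccc(OCc3ccccc3)c2)ccc1OC
F4 | step 3 | (E)-4-[4-(5-{2-[3-(benzyloxy)phenyl]ethenyl}-2-methoxyphenoxy)phenyl]but-3-en-2-one (stilbene E/Z mixture) | CC(=O)/C=C/c1ccc(cc1)Oc1cc(C=Cc2cccc(OCc3ccccc3)c2)ccc1OC
F5 | step 5 | methyl 3-[4-(5-{2-[3-(benzyloxy)phenyl]ethenyl}-2-methoxyphenoxy)phenyl]propanoate (E/Z mixture) | COC(=O)CCc1ccc(cc1)Oc1cc(C=Cc2cccc(OCc3ccccc3)c2)ccc1OC
F6 | step 5 | methyl 3-(4-{5-[2-(3-hydroxyphenyl)ethyl]-2-methoxyphenoxy}phenyl)propanoate | COC(=O)CCc1ccc(cc1)Oc1cc(CCc2cccc(O)c2)ccc1OC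
F7 | step 5 | 1-chloro-4-(4-{5-[2-(3-hydroxyphenyl)ethyl]-2-methoxyphenoxy}phenyl)butan-2-one | ClCC(=O)CCc1ccc(cc1)Oc1cc(CCc2cccc(O)c2)ccc1OC
F8 | step 6 | 1-hydroxy-4-(4-{5-[2-(3-hydroxyphenyl)ethyl]-2-methoxyphenoxy}phenyl)butan-2-one | OCC(=O)CCc1ccc(cc1)Oc1cc(CCc2cccc(O)c2)ccc1OC
F9 | step 8 | trimethylsilyl dienol ether of 16 (2-silyloxy-1,3-diene, racemic) | C[Si](C)(C)OC1=CCC2C(=C1)CCc1ccc(cc1)Oc1cc(ccc1OC)CCc1cccc(c1)O2
A1 | alternative 1 | open-chain bisphenol: ring C 2,6-dibromophenol, ring B 2,6-dichlorophenol, ring A methyl ether | COc1ccc(Oc2cccc(CCc3cc(Br)c(O)c(Br)c3)c2)c(CCc2cc(Cl)c(O)c(Cl)c2)c1
A2 | alternative 1 | halogenated macrocycle with free ring C phenol and ring A methyl ether | COc1ccc2c(c1)CCc1cc(Cl)c(c(Cl)c1)Oc1cc(cc(Br)c1O)CCc1cccc(c1)O2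
A3 | alternative 2 | tethered 2-aryloxybuta-1,3-diene and ethynyl ketone | COc1ccc(Oc2cccc(CCc3ccc(OC)c(OC(=C)C=C)c3)c2)c(CC(=O)C#C)c1
A4 | alternative 2 | macrocyclic 1-acyl-4-aryloxycyclohexa-1,4-diene | COc1ccc2c(c1)CC(=O)C1=CCC(=CC1)Oc1cc(ccc1OC)CCc1cccc(c1)O2
A5 | alternative 3 | open-chain ring A phenol carrying a 5-substituted 3-chlorocyclohex-2-enone (racemic) | COc1ccc(O)c(c1)CCc1ccc(cc1)Oc1cc(ccc1OC)CCC1CC(Cl)=CC(=O)C1
A6 | alternative 3 | macrocyclic vinylogous aryl ester (racemic) | COc1ccc2c(c1)CCc1ccc(cc1)Oc1cc(ccc1OC)CCC1CC(=CC(=O)C1)O2
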